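## Plan

- Retrosynthesis: the C8–prenyl bond is cut first and traced back to an O5 prenyl ether. Next come the C2–H bond (flavanone back to flavone) and the two bonds of C3 (C3–C2 and C3–C4), which leaves a 2‑aryl‑3‑silyloxybenzofuran. That is cut at its C2–C3 bond to a PMB‑protected salicylate, and ring A goes back to 2‑methylresorcinol.
- Enabling feature: ring C (O1, C2, C3, C4, C4a, C8a) is a benzofuranone ring plus the single carbon C3. Without C3, C2 and C4 are the two ends of the enol ether C=C bond of a benzofuran, which can take up a carbene carbon between them.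
- Forward order: ring A is completed (C–H borylation/oxidation, PMB ether, ortho‑metalation/ester), then the five‑membered oxygen ring is closed by carbanion acylation and enlarged to ring C by dibromocarbene. The prenyl chain is joined last at O5 and moved to C8 by a Claisen–Cope sequence.
- Stereochemistry: the only stereocentre, C2 (S), comes from a ligand‑controlled copper hydride conjugate reduction of the flavone. Every later step is neutral or acidic, so the flavanone should not open to the chalcone.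

Key step: step 6

Assumption: the facial sense of the copper hydride/(S)‑DTBM‑SEGPHOS catalyst on flavone 20 cannot be fixed on paper. The (S) ligand is written, and its mirror image would be used instead if a pilot run points to the (2R) series.

## Route

Step 1
Reactants: 1 2‑methylresorcinol; 2 chloromethyl methyl ether
Product: 3 1,3‑bis(methoxymethoxy)‑2‑methylbenzene
Conditions: NaH, DMF, 0 °C → rt
Reagents that add atoms: chloromethyl methyl ether (2), COCCl
Why: Double Williamson‑type O‑alkylation of the sodium phenoxides with the reactive α‑chloro ether gives the bis‑MOM ether, which masks O5 and O7 with groups that tolerate organolithiums, tert‑butoxide and hydride reagents.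

Step 2
Reactants: 3 1,3‑bis(methoxymethoxy)‑2‑methylbenzene; 4 bis(pinacolato)diboron; 5 hydrogen peroxide
Product: 7 3,5‑bis(methoxymethoxy)‑4‑methylphenol, via arylboronate 6 (not isolated)
Conditions: [Ir(OMe)(cod)]2 (1.5 mol%), 4,4′‑di‑tert‑butyl‑2,2′‑bipyridine, B2pin2, THF, 80 °C; then aq. NaOH, 30% H2O2, 0 °C → rt
Reagents that add atoms: bis(pinacolato)diboron (4), CC1(C)OB(OC1(C)C)B1OC(C)(C)C(C)(C)O1 (boryl group of 6 only); hydrogen peroxide (5), OO
Why: Sterically controlled iridium‑catalysed aromatic C–H borylation reaches only C5, the one ring position without an ortho substituent, and basic peroxide oxidation of the C–B bond then gives the phenol whose oxygen becomes O1, with the MOM acetals left intact.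

Step 3
Reactants: 7 3,5‑bis(methoxymethoxy)‑4‑methylphenol; 8 4‑methoxybenzyl chloride
Product: 9 5‑[(4‑methoxyphenyl)methoxy]‑1,3‑bis(methoxymethoxy)‑2‑methylbenzene
Conditions: K2CO3, DMF, 50 °C
Reagents that add atoms: 4‑methoxybenzyl chloride (8), COc1ccc(CCl)cc1
Why: Williamson ether synthesis on the phenoxide installs the PMB group, which serves both as the protecting group of O1 and as the source of C2 with its 4‑methoxyphenyl ring.

Step 4
Reactants: 9 5‑[(4‑methoxyphenyl)methoxy]‑1,3‑bis(methoxymethoxy)‑2‑methylbenzene; 10 methyl chloroformate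
Product: 12 methyl 6‑[(4‑methoxyphenyl)methoxy]‑2,4‑bis(methoxymethoxy)‑3‑methylbenzoate, via aryllithium 11 (not isolated)
Conditions: n‑BuLi (1.1 equiv), THF, 0 °C; then inverse addition to ClCO2Me (3 equiv), THF, −78 °C
Reagents that add atoms: n‑butyllithium, [Li]CCCC (lithium of 11 only); methyl chloroformate (10), COC(Cl)=O
Why: Directed ortho‑metalation occurs at the ring C–H flanked by the MOM and PMB ether oxygens (the two such positions are equivalent and are the only ring hydrogens), and trapping with the chloroformate gives the methyl ester that will become C4.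

Step 5
Reactants: 12 methyl 6‑[(4‑methoxyphenyl)methoxy]‑2,4‑bis(methoxymethoxy)‑3‑methylbenzoate; 13 tert‑butyldimethylsilyl trifluoromethanesulfonate
Product: 15 3‑(tert‑butyldimethylsilyloxy)‑2‑(4‑methoxyphenyl)‑4,6‑bis(methoxymethoxy)‑5‑methyl‑1‑benzofuran, via lithium benzofuran‑3‑olate 14 (not isolated)
Conditions: LiN(iPr)2 (2.5 equiv), THF, −78 → 0 °C; then TBSOTf (3 equiv), −78 °C → rt; filtration through Et3N‑deactivated silica
Reagents that add atoms: lithium diisopropylamide, CC(C)N([Li])C(C)C (lithium of 14 only); tert‑butyldimethylsilyl trifluoromethanesulfonate (13), CC(C)(C)[Si](C)(C)OS(=O)(=O)C(F)(F)F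
Why: Intramolecular Claisen‑type acylation, the ester counterpart of the base‑induced cyclisations of ortho‑carbonyl aryl benzyl ethers to 2‑arylbenzofurans: the amide base removes a benzylic α‑oxy proton, the carbanion closes 5‑exo onto the neighbouring ester with loss of methoxide, the second equivalent of base turns the benzofuranone into the aromatic 3‑oxidobenzofuran, and O‑silylation in the same flask avoids isolating the air‑sensitive 2‑arylbenzofuranone.

Step 6
Reactants: 15 3‑(tert‑butyldimethylsilyloxy)‑2‑(4‑methoxyphenyl)‑4,6‑bis(methoxymethoxy)‑5‑methyl‑1‑benzofuran; 16 bromoform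
Product: 19 3‑bromo‑2‑(4‑methoxyphenyl)‑5,7‑bis(methoxymethoxy)‑6‑methyl‑4H‑chromen‑4‑one, via dibromocyclopropane 17 (not isolated), via 4‑silyloxyflavylium bromide 18 (not isolated)
Conditions: CHBr3 (2 equiv), KOtBu (2.5 equiv), hexane–toluene, −20 °C → rt; aq. NaHCO3 work‑up
Reagents that add atoms: bromoform (16), BrC(Br)Br
Why: Proposed new method: dibromocarbene, formed by α‑elimination from bromoform and KOtBu, should add as an electrophile to the C2=C3 bond of 15, and the cis‑fused dibromocyclopropane 17 should then ionise the bromide lying syn to the oxygen ring with concerted disrotatory cleavage of the old C2–C3 bond (cyclopropyl‑to‑allyl cation opening) to give the 4‑silyloxy‑3‑bromoflavylium ion 18, which loses its silyl group to bromide and leaves the 4‑pyranone 19. The closest known reaction types are the dihalocarbene one‑carbon ring expansion of cyclic silyl enol ethers to 2‑haloenones and the carbon‑atom insertion into indoles that gives 3‑haloquinolines; what is new is the 2‑aryl‑3‑silyloxybenzofuran substrate. Ring C, the only ring made, closes by electrocyclic ring expansion of the furan ring, the carbene carbon becoming C3 with new bonds to C2 and C4, driven by release of cyclopropane strain and by formation of the aromatic benzopyrylium. No stereocentre is formed, since 17 is a racemic transient and 19 is planar. The step needs chemoselective attack at the enol ether bond and not at the two alkoxy‑substituted benzene rings, which should be secured because that bond is the only non‑benzenoid π bond and carries two oxygen donors, and because no prenyl double bond is present yet to compete.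

Step 7
Reactants: 19 3‑bromo‑2‑(4‑methoxyphenyl)‑5,7‑bis(methoxymethoxy)‑6‑methyl‑4H‑chromen‑4‑one
Product: 20 2‑(4‑methoxyphenyl)‑5,7‑bis(methoxymethoxy)‑6‑methyl‑4H‑chromen‑4‑one
Conditions: Pd(PPh3)4 (5 mol%), HCO2Na, DMF, 80 °C
Reagents that add atoms: none
Why: Palladium‑catalysed hydrodehalogenation: zerovalent palladium inserts into the C3–Br bond, formate replaces bromide and decarboxylates to a palladium hydride, and reductive elimination places hydrogen on C3 without touching the C2=C3 bond or the acetals.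

Step 8
Reactants: 20 2‑(4‑methoxyphenyl)‑5,7‑bis(methoxymethoxy)‑6‑methyl‑4H‑chromen‑4‑one
Product: 21 (2S)‑2‑(4‑methoxyphenyl)‑5,7‑bis(methoxymethoxy)‑6‑methylchroman‑4‑one
Conditions: Cu(OAc)2·H2O (5 mol%), (S)‑DTBM‑SEGPHOS (5.5 mol%), (EtO)2MeSiH, t‑BuOH, toluene, 0 °C → rt
Reagents that add atoms: none
Why: Copper hydride‑catalysed asymmetric conjugate reduction, as established for chromones: the bisphosphine‑bound copper hydride delivers hydride to one enantiotopic face of C2 and tert‑butanol protonates the copper enolate at C3, so the ligand sets the C2 stereocentre (S), and the absence of strong base keeps the flavanone from opening.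

Step 9
Reactants: 21 (2S)‑2‑(4‑methoxyphenyl)‑5,7‑bis(methoxymethoxy)‑6‑methylchroman‑4‑one
Product: 22 (2S)‑5‑hydroxy‑7‑(methoxymethoxy)‑2‑(4‑methoxyphenyl)‑6‑methylchroman‑4‑one
Conditions: I2 (cat.), MeOH, rt, stopped at mono‑cleavage
Reagents that add atoms: none
Why: Mild acid‑catalysed acetal exchange with methanol (HI formed in situ) should remove the MOM group peri to the carbonyl first, because hydrogen bonding to C4=O assists protonation at O5 and stabilises the freed chelated phenol, while the 7‑O‑MOM group and the C2 stereocentre are expected to remain.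

Step 10
Reactants: 22 (2S)‑5‑hydroxy‑7‑(methoxymethoxy)‑2‑(4‑methoxyphenyl)‑6‑methylchroman‑4‑one; 23 3‑methylbut‑2‑en‑1‑ol
Product: 24 (2S)‑7‑(methoxymethoxy)‑2‑(4‑methoxyphenyl)‑6‑methyl‑5‑[(3‑methylbut‑2‑en‑1‑yl)oxy]chroman‑4‑one
Conditions: PPh3, DIAD, THF, 0 °C → rt
Reagents that add atoms: 3‑methylbut‑2‑en‑1‑ol (23), CC(C)=CCO
Why: Mitsunobu etherification: the phenoxide displaces triphenylphosphine oxide from the prenyl oxyphosphonium ion at the primary carbon, a base‑free alkylation of the chelated 5‑OH that has precedent on 7‑O‑protected 5‑hydroxyflavanones and avoids retro‑oxa‑Michael racemisation.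

Step 11
Reactants: 24 (2S)‑7‑(methoxymethoxy)‑2‑(4‑methoxyphenyl)‑6‑methyl‑5‑[(3‑methylbut‑2‑en‑1‑yl)oxy]chroman‑4‑one
Product: 27 (2S)‑5‑hydroxy‑7‑(methoxymethoxy)‑2‑(4‑methoxyphenyl)‑6‑methyl‑8‑(3‑methylbut‑2‑en‑1‑yl)chroman‑4‑one, via ortho‑dienone 25 (not isolated), via para‑dienone 26 (not isolated)
Conditions: Eu(fod)3 (10 mol%), CHCl3, 60 °C
Reagents that add atoms: none
Why: Lewis acid‑accelerated aromatic Claisen–Cope rearrangement: the [3,3] shift from O5 to C6 gives a dienone that cannot enolise because C6 carries the methyl group, so a second [3,3] shift carries the allyl unit to C8 and tautomerisation restores the phenol, the two allylic inversions returning a normal prenyl group and leaving C2 untouched.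

Step 12
Reactants: 27 (2S)‑5‑hydroxy‑7‑(methoxymethoxy)‑2‑(4‑methoxyphenyl)‑6‑methyl‑8‑(3‑methylbut‑2‑en‑1‑yl)chroman‑4‑one
Product: 28 (2S)‑5,7‑dihydroxy‑2‑(4‑methoxyphenyl)‑6‑methyl‑8‑(3‑methylbut‑2‑en‑1‑yl)chroman‑4‑one
Conditions: 3 M aq. HCl, MeOH, rt → 40 °C
Reagents that add atoms: none
Why: Acid‑catalysed methanolysis of the last MOM acetal under conditions mild enough to spare the prenyl double bond (no chroman formation) and the acid‑stable C2 stereocentre.

## Compound list

1 | 2‑methylresorcinol | Cc1c(O)cccc1O | starting material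
2 | chloromethyl methyl ether | COCCl | starting material
3 | 1,3‑bis(methoxymethoxy)‑2‑methylbenzene | COCOc1cccc(OCOC)c1C | intermediate
4 | bis(pinacolato)diboron | CC1(C)OB(OC1(C)C)B1OC(C)(C)C(C)(C)O1 | starting material
5 | hydrogen peroxide | OO | starting material
6 | 2‑[3,5‑bis(methoxymethoxy)‑4‑methylphenyl]‑4,4,5,5‑tetramethyl‑1,3,2‑dioxaborolane (not isolated) | COCOc1cc(B2OC(C)(C)C(C)(C)O2)cc(OCOC)c1C | intermediate
7 | 3,5‑bis(methoxymethoxy)‑4‑methylphenol | COCOc1cc(O)cc(OCOC)c1C | intermediate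
8 | 4‑methoxybenzyl chloride | COc1ccc(CCl)cc1 | starting material
9 | 5‑[(4‑methoxyphenyl)methoxy]‑1,3‑bis(methoxymethoxy)‑2‑methylbenzene | COCOc1cc(OCc2ccc(OC)cc2)cc(OCOC)c1C | intermediate
10 | methyl chloroformate | COC(Cl)=O | starting material
11 | [6‑[(4‑methoxyphenyl)methoxy]‑2,4‑bis(methoxymethoxy)‑3‑methylphenyl]lithium (not isolated) | [Li]c1c(OCOC)c(C)c(OCOC)cc1OCc1ccc(OC)cc1 | intermediate
12 | methyl 6‑[(4‑methoxyphenyl)methoxy]‑2,4‑bis(methoxymethoxy)‑3‑methylbenzoate | COC(=O)c1c(OCOC)c(C)c(OCOC)cc1OCc1ccc(OC)cc1 | intermediate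
13 | tert‑butyldimethylsilyl trifluoromethanesulfonate | CC(C)(C)[Si](C)(C)OS(=O)(=O)C(F)(F)F | starting material
14 | lithium 2‑(4‑methoxyphenyl)‑4,6‑bis(methoxymethoxy)‑5‑methyl‑1‑benzofuran‑3‑olate (not isolated) | [Li+].[O-]c1c(-c2ccc(OC)cc2)oc2cc(OCOC)c(C)c(OCOC)c12 | intermediate
15 | 3‑(tert‑butyldimethylsilyloxy)‑2‑(4‑methoxyphenyl)‑4,6‑bis(methoxymethoxy)‑5‑methyl‑1‑benzofuran | COc1ccc(-c2oc3cc(OCOC)c(C)c(OCOC)c3c2O[Si](C)(C)C(C)(C)C)cc1 | intermediate
16 | bromoform | BrC(Br)Br | starting material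
17 | 1,1‑dibromo‑6b‑(tert‑butyldimethylsilyloxy)‑1a‑(4‑methoxyphenyl)‑4,6‑bis(methoxymethoxy)‑5‑methyl‑1a,6b‑dihydro‑1H‑cyclopropa[b][1]benzofuran (racemic, cis‑fused, not isolated) | COc1ccc(C23Oc4cc(OCOC)c(C)c(OCOC)c4C2(O[Si](C)(C)C(C)(C)C)C3(Br)Br)cc1 | intermediate
18 | 3‑bromo‑4‑(tert‑butyldimethylsilyloxy)‑2‑(4‑methoxyphenyl)‑5,7‑bis(methoxymethoxy)‑6‑methylchromenylium bromide (not isolated) | COc1ccc(-c2[o+]c3cc(OCOC)c(C)c(OCOC)c3c(O[Si](C)(C)C(C)(C)C)c2Br)cc1.[Br-] | intermediate
19 | 3‑bromo‑2‑(4‑methoxyphenyl)‑5,7‑bis(methoxymethoxy)‑6‑methyl‑4H‑chromen‑4‑one | COc1ccc(-c2oc3cc(OCOC)c(C)c(OCOC)c3c(=O)c2Br)cc1 | intermediate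
20 | 2‑(4‑methoxyphenyl)‑5,7‑bis(methoxymethoxy)‑6‑methyl‑4H‑chromen‑4‑one | COc1ccc(-c2cc(=O)c3c(OCOC)c(C)c(OCOC)cc3o2)cc1 | intermediate
21 | (2S)‑2‑(4‑methoxyphenyl)‑5,7‑bis(methoxymethoxy)‑6‑methylchroman‑4‑one | COc1ccc([C@@H]2CC(=O)c3c(OCOC)c(C)c(OCOC)cc3O2)cc1 | intermediate
22 | (2S)‑5‑hydroxy‑7‑(methoxymethoxy)‑2‑(4‑methoxyphenyl)‑6‑methylchroman‑4‑one | COc1ccc([C@@H]2CC(=O)c3c(O)c(C)c(OCOC)cc3O2)cc1 | intermediate
23 | 3‑methylbut‑2‑en‑1‑ol | CC(C)=CCO | starting material
24 | (2S)‑7‑(methoxymethoxy)‑2‑(4‑methoxyphenyl)‑6‑methyl‑5‑[(3‑methylbut‑2‑en‑1‑yl)oxy]chroman‑4‑one | COc1ccc([C@@H]2CC(=O)c3c(OCC=C(C)C)c(C)c(OCOC)cc3O2)cc1 | intermediate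
25 | (2S)‑7‑(methoxymethoxy)‑2‑(4‑methoxyphenyl)‑6‑methyl‑6‑(2‑methylbut‑3‑en‑2‑yl)‑2,3‑dihydro‑4H‑chromene‑4,5(6H)‑dione (both C6 epimers, not isolated) | COc1ccc([C@@H]2CC(=O)C3=C(O2)C=C(OCOC)C(C)(C(C)(C)C=C)C3=O)cc1 | intermediate
26 | (2S)‑7‑(methoxymethoxy)‑2‑(4‑methoxyphenyl)‑6‑methyl‑8‑(3‑methylbut‑2‑en‑1‑yl)‑2,3‑dihydro‑4H‑chromene‑4,5(8H)‑dione (both C8 epimers, not isolated) | COc1ccc([C@@H]2CC(=O)C3=C(O2)C(CC=C(C)C)C(OCOC)=C(C)C3=O)cc1 | intermediate
27 | (2S)‑5‑hydroxy‑7‑(methoxymethoxy)‑2‑(4‑methoxyphenyl)‑6‑methyl‑8‑(3‑methylbut‑2‑en‑1‑yl)chroman‑4‑one | COc1ccc([C@@H]2CC(=O)c3c(O)c(C)c(OCOC)c(CC=C(C)C)c3O2)cc1 | intermediate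
28 | (2S)‑5,7‑dihydroxy‑2‑(4‑methoxyphenyl)‑6‑methyl‑8‑(3‑methylbut‑2‑en‑1‑yl)chroman‑4‑one | COc1ccc([C@@H]2CC(=O)c3c(O)c(C)c(O)c(CC=C(C)C)c3O2)cc1 | target

## Count and risks

Total step count: 12. Longest linear sequence: 12 steps, from 2‑methylresorcinol.

Steps most likely to fail:

1. Step 6 (proposed new method). The carbene may attack the alkoxy‑substituted benzene rings, tert‑butoxide may strip the silyl group before cyclopropanation, or the dibromocyclopropane may fail to ionise. The fallback uses known ynone chemistry and sets out from PMB ether 9. Lithiation as in step 4 and acylation of the aryllithium with N‑methoxy‑N‑methyl‑3‑(4‑methoxyphenyl)prop‑2‑ynamide F1 (from commercial 3‑(4‑methoxyphenyl)propiolic acid, MeNHOMe·HCl and EDC) should give 1‑[6‑[(4‑methoxyphenyl)methoxy]‑2,4‑bis(methoxymethoxy)‑3‑methylphenyl]‑3‑(4‑methoxyphenyl)prop‑2‑yn‑1‑one F2. DDQ in wet CH2Cl2 would remove the PMB group to give 1‑[6‑hydroxy‑2,4‑bis(methoxymethoxy)‑3‑methylphenyl]‑3‑(4‑methoxyphenyl)prop‑2‑yn‑1‑one F3. Et2NH in EtOH (conjugate addition of the amine, then 6‑endo closure with loss of the amine) should then give flavone 20, where the route is rejoined before step 8.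

2. Step 5. Deprotonation of the electron‑rich PMB methylene may be slow and be overtaken by [1,2]‑Wittig rearrangement or ring metalation, and the enolate may oxidise before silylation. The fallback sets out from ester 12. DDQ in wet CH2Cl2 would give methyl 6‑hydroxy‑2,4‑bis(methoxymethoxy)‑3‑methylbenzoate F4. O‑alkylation with commercial methyl 2‑bromo‑2‑(4‑methoxyphenyl)acetate (K2CO3, DMF) would give methyl 6‑[2‑methoxy‑1‑(4‑methoxyphenyl)‑2‑oxoethoxy]‑2,4‑bis(methoxymethoxy)‑3‑methylbenzoate F5, in which the proton to be removed is activated by an ester. Dieckmann cyclisation (LiN(SiMe3)2, THF, −78 °C, cold quench to outrun retro‑Claisen cleavage) should give methyl 2‑(4‑methoxyphenyl)‑4,6‑bis(methoxymethoxy)‑5‑methyl‑3‑oxo‑2,3‑dihydro‑1‑benzofuran‑2‑carboxylate F6. Krapcho decarbomethoxylation (LiCl, wet DMSO, 120 °C, under argon) would give 2‑(4‑methoxyphenyl)‑4,6‑bis(methoxymethoxy)‑5‑methyl‑1‑benzofuran‑3(2H)‑one F7, and TBSOTf/Et3N in CH2Cl2 returns to the route at 15.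

3. Step 8. The hindered, electron‑rich flavone may react with poor facial selectivity or suffer competing 1,2‑reduction. The fallback sets out from flavone 20. Achiral conjugate reduction with LiBH(s‑Bu)3 (THF, −78 °C) should give racemic 2‑(4‑methoxyphenyl)‑5,7‑bis(methoxymethoxy)‑6‑methylchroman‑4‑one F8. Kinetic resolution by asymmetric transfer hydrogenation (Cp*RhCl[(R,R)‑TsDPEN] or its mirror image, whichever consumes the (2R) ketone faster, HCO2H/Et3N, EtOAc) would reduce the unwanted enantiomer to (2R,4R)‑2‑(4‑methoxyphenyl)‑5,7‑bis(methoxymethoxy)‑6‑methylchroman‑4‑ol F9. The unreacted (2S) ketone is 21, where the route is rejoined before step 9.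

## Further compounds

F1 | step 6 | N‑methoxy‑N‑methyl‑3‑(4‑methoxyphenyl)prop‑2‑ynamide | COc1ccc(C#CC(=O)N(C)OC)cc1
F2 | step 6 | 1‑[6‑[(4‑methoxyphenyl)methoxy]‑2,4‑bis(methoxymethoxy)‑3‑methylphenyl]‑3‑(4‑methoxyphenyl)prop‑2‑yn‑1‑one | COc1ccc(C#CC(=O)c2c(OCOC)c(C)c(OCOC)cc2OCc2ccc(OC)cc2)cc1
F3 | step 6 | 1‑[6‑hydroxy‑2,4‑bis(methoxymethoxy)‑3‑methylphenyl]‑3‑(4‑methoxyphenyl)prop‑2‑yn‑1‑one | COc1ccc(C#CC(=O)c2c(OCOC)c(C)c(OCOC)cc2O)cc1
F4 | step 5 | methyl 6‑hydroxy‑2,4‑bis(methoxymethoxy)‑3‑methylbenzoate | COC(=O)c1c(O)cc(OCOC)c(C)c1OCOC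
F5 | step 5 | methyl 6‑[2‑methoxy‑1‑(4‑methoxyphenyl)‑2‑oxoethoxy]‑2,4‑bis(methoxymethoxy)‑3‑methylbenzoate (racemic) | COC(=O)C(Oc1cc(OCOC)c(C)c(OCOC)c1C(=O)OC)c1ccc(OC)cc1
F6 | step 5 | methyl 2‑(4‑methoxyphenyl)‑4,6‑bis(methoxymethoxy)‑5‑methyl‑3‑oxo‑2,3‑dihydro‑1‑benzofuran‑2‑carboxylate (racemic) | COC(=O)C1(c2ccc(OC)cc2)Oc2cc(OCOC)c(C)c(OCOC)c2C1=O
F7 | step 5 | 2‑(4‑methoxyphenyl)‑4,6‑bis(methoxymethoxy)‑5‑methyl‑1‑benzofuran‑3(2H)‑one (racemic) | COc1ccc(C2Oc3cc(OCOC)c(C)c(OCOC)c3C2=O)cc1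
F8 | step 8 | 2‑(4‑methoxyphenyl)‑5,7‑bis(methoxymethoxy)‑6‑methylchroman‑4‑one (racemic) | COc1ccc(C2CC(=O)c3c(OCOC)c(C)c(OCOC)cc3O2)cc1
F9 | step 8 | (2R,4R)‑2‑(4‑methoxyphenyl)‑5,7‑bis(methoxymethoxy)‑6‑methylchroman‑4‑ol | COc1ccc([C@H]2C[C@@H](O)c3c(OCOC)c(C)c(OCOC)cc3O2)cc1
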